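## Retrosynthetic overview

1. Both C6–C3 halves of the target come from one cheap acid, 1; two molecules are joined as the symmetric anhydride 2.
2. Key disconnection, C3–C4 of the oxolane: an enantioselective intramolecular Rauhut–Currier reaction makes one arm of 2 the nucleophile and the other the acceptor. It gives the six-membered cyclic anhydride 3 with the aryl-bearing stereocentre and the E-benzylidene; methanol opens 3 to half-ester 4.
3. Second disconnection, O1–C2 of the oxolane: alpha-iodination of the ester arm of 4 (iodide 5) and invertive closure by the carboxylate give the trans gamma-lactone 6.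
4. Last step: cleavage of the four aryl methyl ethers of 6 gives target 7.
5. Ring order: glutaric anhydride ring (temporary), then the gamma-lactone; both benzene rings are bought.

Assumption: the sense of induction of the new phosphine-catalysed step cannot be known beforehand. The route is written for the catalyst antipode that gives (4S)-3; the first run shows which hand of the valine-derived catalyst that is.

## Route

Step 1
Reactants: 1 (2E)-3-(3,4-dimethoxyphenyl)prop-2-enoic acid (two molecules)
Product: 2 (2E)-3-(3,4-dimethoxyphenyl)prop-2-enoic anhydride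
Conditions: N,N'-dicyclohexylcarbodiimide (0.5 equiv per acid), CH2Cl2, 0 to 25 °C
Reagents that add atoms: none
Why: Carbodiimide dehydration of a carboxylic acid (O-acylisourea attacked by a second carboxylate) gives the symmetric anhydride and insoluble urea; no stereocentre is formed and the E alkenes are untouched.

Step 2
Reactants: 2 (2E)-3-(3,4-dimethoxyphenyl)prop-2-enoic anhydride
Product: 4 (2E,3S)-3-(3,4-dimethoxyphenyl)-2-[(3,4-dimethoxyphenyl)methylidene]-5-methoxy-5-oxopentanoic acid, via cyclic anhydride 3 (not isolated)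
Conditions: N-[1-(diphenylphosphanyl)-3-methylbutan-2-yl]-4-methylbenzenesulfonamide (10 mol%, whichever enantiomer gives (4S)-3), toluene (0.02 M), 25 °C; then MeOH (5 equiv), 4-(dimethylamino)pyridine (10 mol%), 0 to 25 °C
Reagents that add atoms: methanol, CO
Why: Proposed new method: Rauhut–Currier cycloisomerisation in which the phosphine adds to the beta-carbon of one cinnamoyl arm of the C2v-symmetric anhydride, the zwitterionic enolate attacks the beta-carbon of the other arm (6-endo Michael addition inside the chiral ion pair, which sets the S centre), and proton transfer with loss of the phosphine gives the E-benzylidene; the closest known reaction type is the enantioselective phosphine-catalysed intramolecular Rauhut–Currier desymmetrisation of acrylate-tethered dienones, and methanol then opens the non-conjugated carbonyl as it does in itaconic anhydride.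

Step 3
Reactants: 4 (2E,3S)-3-(3,4-dimethoxyphenyl)-2-[(3,4-dimethoxyphenyl)methylidene]-5-methoxy-5-oxopentanoic acid
Product: 6 methyl (2S,3S,4E)-3-(3,4-dimethoxyphenyl)-4-[(3,4-dimethoxyphenyl)methylidene]-5-oxooxolane-2-carboxylate, via iodo ester 5 (not isolated)
Conditions: LiN(iPr)2 (2.2 equiv), THF, −78 °C; I2 (1.05 equiv), −78 to 0 °C; then Bu4NI (0.2 equiv), DMF, 25 °C
Reagents that add atoms: none
Why: Enolate alpha-iodination followed by intramolecular carboxylate SN2 (5-exo-tet lactonisation): the two C–I epimers interconvert by iodide exchange and the one that closes with inversion to the trans lactone (aryl and CO2Me on opposite faces) reacts faster, which sets C2 as S under control of the existing centre.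

Step 4
Reactants: 6 methyl (2S,3S,4E)-3-(3,4-dimethoxyphenyl)-4-[(3,4-dimethoxyphenyl)methylidene]-5-oxooxolane-2-carboxylate
Product: 7 methyl (2S,3S,4E)-3-(3,4-dihydroxyphenyl)-4-[(3,4-dihydroxyphenyl)methylidene]-5-oxooxolane-2-carboxylate
Conditions: BBr3 (6 equiv), CH2Cl2, −78 to 0 °C; then H2O, 0 °C
Reagents that add atoms: none
Why: Lewis acid ether cleavage (BBr3 demethylation of aryl methyl ethers) is faster at low temperature than attack on the methyl ester or the lactone, and neither stereocentre nor the alkene is touched.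

## Compound list

1 | (2E)-3-(3,4-dimethoxyphenyl)prop-2-enoic acid (3,4-dimethoxycinnamic acid) | COc1ccc(/C=C/C(=O)O)cc1OC | starting material
2 | (2E)-3-(3,4-dimethoxyphenyl)prop-2-enoic anhydride | COc1ccc(/C=C/C(=O)OC(=O)/C=C/c2ccc(OC)c(OC)c2)cc1OC | intermediate
3 | (3E,4S)-4-(3,4-dimethoxyphenyl)-3-[(3,4-dimethoxyphenyl)methylidene]oxane-2,6-dione | O=C1OC(=O)/C(=C/c2ccc(OC)c(OC)c2)[C@@H](C1)c1ccc(OC)c(OC)c1 | intermediate
4 | (2E,3S)-3-(3,4-dimethoxyphenyl)-2-[(3,4-dimethoxyphenyl)methylidene]-5-methoxy-5-oxopentanoic acid | OC(=O)/C(=C/c2ccc(OC)c(OC)c2)[C@@H](CC(=O)OC)c1ccc(OC)c(OC)c1 | intermediate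
5 | (2E,3S,4R)-3-(3,4-dimethoxyphenyl)-2-[(3,4-dimethoxyphenyl)methylidene]-4-iodo-5-methoxy-5-oxopentanoic acid (lithium salt in the flask; the 4S epimer equilibrates with it) | OC(=O)/C(=C/c2ccc(OC)c(OC)c2)[C@@H]([C@@H](I)C(=O)OC)c1ccc(OC)c(OC)c1 | intermediate
6 | methyl (2S,3S,4E)-3-(3,4-dimethoxyphenyl)-4-[(3,4-dimethoxyphenyl)methylidene]-5-oxooxolane-2-carboxylate | COC(=O)[C@H]1OC(=O)/C(=C/c2ccc(OC)c(OC)c2)[C@@H]1c1ccc(OC)c(OC)c1 | intermediate
7 | methyl (2S,3S,4E)-3-(3,4-dihydroxyphenyl)-4-[(3,4-dihydroxyphenyl)methylidene]-5-oxooxolane-2-carboxylate | COC(=O)[C@H]1OC(=O)/C(=C/c2ccc(O)c(O)c2)[C@@H]1c1ccc(O)c(O)c1 | target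

## Step count and risks

Total step count: 4. Longest linear sequence: 4.

The three steps most likely to fail are steps 2, 3 and 4.

**Step 2.** The phosphine may not add to a beta-aryl acceptor, may be tied up as an acylphosphonium salt, or the sulfonamide N–H may be acylated; the enantioselectivity is untested. The fallback sets out from 1 and comes back to the route at 6; it replaces the symmetry-breaking cyclisation by a dynamic kinetic resolution.
- Compound 1 is hydrogenated and esterified in one pot (H2, Pd/C, MeOH, cat. H2SO4) to methyl 3-(3,4-dimethoxyphenyl)propanoate F1.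
- Its lithium enolate (LiN(iPr)2, THF, −78 °C) is added to 3,4-dimethoxybenzaldehyde, the aldolate is acetylated in the flask (Ac2O) to the beta-acetoxy ester F2, and 1,8-diazabicyclo[5.4.0]undec-7-ene eliminates acetic acid to give methyl (2E)-2-[(3,4-dimethoxyphenyl)methyl]-3-(3,4-dimethoxyphenyl)prop-2-enoate F3.
- KOtBu and dimethyl oxalate in THF (Claisen acylation of the 1,3-diarylallyl anion at its benzylic terminus) give the stereolabile keto diester F4.
- Transfer hydrogenation with dynamic kinetic resolution ([RuCl(p-cymene)(N-tosyl-1,2-diphenylethylenediamine)], antipode chosen for the S alcohol, HCO2H/Et3N, DMF) reduces the keto group; the anti hydroxy ester lactonises onto the unsaturated ester with loss of methanol and gives 6.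

**Step 3.** Iodination of the acyclic enolate may be unselective, epimerisation of the iodide may be slower than ring closure (giving cis lactone), or the enolate may dimerise oxidatively. The fallback sets out from 3 and comes back at 6; it moves the C–O bond formation to the rigid cyclic anhydride.
- Step 2 is stopped before the methanol quench and anhydride 3 is isolated.
- Soft enolisation (Me3SiOTf, Et3N, CH2Cl2, 0 °C) gives the silyl ketene acetal F5.
- N-Bromosuccinimide at −78 °C brominates C5 anti to the neighbouring aryl group and gives the trans bromo anhydride F6.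
- NaOMe in MeOH opens the ring at the non-conjugated carbonyl next to the bromide to give the bromo half-ester carboxylate F7, which closes by intramolecular SN2 with inversion to 6.

**Step 4.** BBr3 may also cleave the methyl ester or open the lactone before all four ethers are gone. The fallback sets out from 6 and comes back at 7; it deprotects exhaustively and then rebuilds the ester.
- Excess BBr3 at 25 °C removes the four ether methyl groups and the ester methyl group and, after aqueous work-up, gives the tetrahydroxy acid F8.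
- Fischer esterification of its only carboxylic acid (MeOH, HCl from acetyl chloride, 0 to 25 °C) gives 7.

## Further compounds

F1 | step 2 | methyl 3-(3,4-dimethoxyphenyl)propanoate | COC(=O)CCc1ccc(OC)c(OC)c1
F2 | step 2 | methyl 3-(acetyloxy)-2-[(3,4-dimethoxyphenyl)methyl]-3-(3,4-dimethoxyphenyl)propanoate (racemic mixture of diastereomers) | COC(=O)C(Cc1ccc(OC)c(OC)c1)C(OC(C)=O)c1ccc(OC)c(OC)c1
F3 | step 2 | methyl (2E)-2-[(3,4-dimethoxyphenyl)methyl]-3-(3,4-dimethoxyphenyl)prop-2-enoate | COC(=O)/C(=C/c1ccc(OC)c(OC)c1)Cc1ccc(OC)c(OC)c1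
F4 | step 2 | dimethyl (2E)-3-(3,4-dimethoxyphenyl)-2-[(3,4-dimethoxyphenyl)methylidene]-4-oxopentanedioate (racemic, stereolabile at C3) | COC(=O)/C(=C/c1ccc(OC)c(OC)c1)C(C(=O)C(=O)OC)c1ccc(OC)c(OC)c1
F5 | step 3 | (3E,4S)-4-(3,4-dimethoxyphenyl)-3-[(3,4-dimethoxyphenyl)methylidene]-6-[(trimethylsilyl)oxy]-3,4-dihydro-2H-pyran-2-one | C[Si](C)(C)OC=1OC(=O)/C(=C/c2ccc(OC)c(OC)c2)[C@@H](C=1)c1ccc(OC)c(OC)c1
F6 | step 3 | (3E,4S,5R)-5-bromo-4-(3,4-dimethoxyphenyl)-3-[(3,4-dimethoxyphenyl)methylidene]oxane-2,6-dione | O=C1OC(=O)/C(=C/c2ccc(OC)c(OC)c2)[C@@H]([C@H]1Br)c1ccc(OC)c(OC)c1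
F7 | step 3 | (2E,3S,4R)-4-bromo-3-(3,4-dimethoxyphenyl)-2-[(3,4-dimethoxyphenyl)methylidene]-5-methoxy-5-oxopentanoic acid (sodium salt in the flask) | OC(=O)/C(=C/c2ccc(OC)c(OC)c2)[C@@H]([C@@H](Br)C(=O)OC)c1ccc(OC)c(OC)c1
F8 | step 4 | (2S,3S,4E)-3-(3,4-dihydroxyphenyl)-4-[(3,4-dihydroxyphenyl)methylidene]-5-oxooxolane-2-carboxylic acid | OC(=O)[C@H]1OC(=O)/C(=C/c2ccc(O)c(O)c2)[C@@H]1c1ccc(O)c(O)c1
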